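The earlier runs and the new flask were generated by integration from invented constants; noise was put on by code.

A small charge of precatalyst, 0.48 mM, sits beside 0.048 M of substrate in spring and in dusk, and the question put to the candidate is how much target each flask ends with.

common to all: substrate 0.048 M; precatalyst 0.48 mM
- amber: partner 0.082 M; temperature 48 °C; run made earlier
- teal: partner 0.13 M; temperature 64 °C; run made earlier
- blue: partner 0.15 M; temperature 48 °C; run made earlier
- spring: partner 0.100 M; at 40 °C throughout; time 0.30 h
- dusk: partner 0.192 M; at 70 °C until 20 min, from then on at 40 °C; time 1.0 h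

| run | time / min | target / % | substrate / % |
|---|---|---|---|
| amber | 8.00 | 10.7 | 78.9 |
| amber | 20.0 | 16.5 | 62.4 |
| amber | 40.0 | 18.4 | 50.4 |
| amber | 60.0 | 16.4 | 43.6 |
| amber | 120 | 10.6 | 32.6 |
| teal | 8.00 | 16.9 | 57.5 |
| teal | 15.0 | 13.0 | 47.8 |
| teal | 25.0 | 9.9 | 38.9 |
| teal | 30.0 | 9.7 | 37.5 |
| teal | 40.0 | 8.5 | 33.2 |
| blue | 8.00 | 18.8 | 66.1 |
| blue | 20.0 | 25.4 | 43.7 |
| blue | 40.0 | 24.3 | 31.0 |
| blue | 60.0 | 19.5 | 24.9 |
| blue | 120 | 12.0 | 15.4 |

(standard deviation of a reading: 0.5 percentage points)

* the flask that ends with the higher amount of target, in percent of the substrate charged, or "neither" when 2 percentage points or less lies between them (spring / dusk / neither)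
* final target, as a percentage of the substrate charged, in spring
* final target, as a percentage of the substrate charged, in dusk

*What can be read from the runs without a rate law?* Divide the rate of target formation by the rate of substrate loss, so that time drops out and target standing over substrate lost remains. At the first readings amber gives 0.507, blue 0.555 and the hotter teal 0.398.

*What do you carry forward?* The mean of amber and blue, 0.531, which I call the target share: target per substrate lost early in a flask, an integral selectivity.

*Why "early"?* Amber's last reading, at 120 min, gives 0.157, but that reading mixes time with conversion. Blue at 8.00 min has lost 33.9% of its substrate and reads 0.555, while amber at 20.0 min has lost 37.6% and reads 0.439: the conversions are of like size and the later reading is lower, though the two runs differ in partner too. So I read "early" as early in time, not as small conversion.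

*Does spring stay early?* Amber's first reading gives a pseudo-first-order constant of 0.0296 min⁻¹ at c(partner) = 0.082 M. I scale it to 0.100 M and take half for the cooling from 48 °C to 40 °C, a rule of thumb and my weakest step. Spring then loses 27.8% of its substrate. Its 18 min are longer than the 8.00 min of those first readings, but spring is cooler, and the hotter teal reads lower at that same time, so as a judgement I keep the share and get 14.7% target.

*And dusk, which is not early?* I let teal's last reading stand for the end of the hot stretch: 8.5% target, 33.2% substrate. The same scaling at c(partner) = 0.192 M over the 40.0 min at 40 °C consumes most of that substrate. I credit half of the share, since target is lost while it forms, and get 15.1%. The two lie 0.38 percentage points apart, inside the margin of 2 points, so I say neither.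

The forecast, which parts from my reckoning on the ground that “dusk's catalyst dies within minutes”, named spring, with 19% in spring and 8% in dusk.

The simulation gives 14.4% in spring and 14.2% in dusk, so the answer is neither.

    partner + precatalyst → catalyst + spent reagent (k = 0.510 L mol⁻¹ min⁻¹, Ea = 73.0 kJ mol⁻¹)
    target + catalyst ⇌ isomer of the product + catalyst, rate k2*[catalyst]*[target] forward; the back reaction follows from the equilibrium constant (k = 110 L mol⁻¹ min⁻¹, Ea = 53.0 kJ mol⁻¹)
    substrate + partner ⇌ target (K = 1.80 L mol⁻¹, k = 1.50 L mol⁻¹ min⁻¹, Ea = 76.0 kJ mol⁻¹, ΔH = −49.0 kJ mol⁻¹)
    substrate + partner ⇌ isomer of the product (K = 15.0 L mol⁻¹, k = 0.580 L mol⁻¹ min⁻¹, Ea = 50.0 kJ mol⁻¹, ΔH = −64.0 kJ mol⁻¹)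
    (constants at 70 °C)

In spring the forward step to the isomer of the product uses substrate at 0.93 of the rate of the forward step to target at the start, and at 0.93 of it after 0.300 h, which makes a forward share of 0.518 against spring's own 0.489 of target over substrate lost. The neighbour flask, like spring but with 0.40 M of partner, leaves 25% of its substrate against spring's 71%, and the same share read on it is 0.479.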